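**Retrosynthesis**
- Remove the silyl groups last. Disconnect the C9–C8 bond (CH2–CH2 between two allylic positions) by allyl-sulfone alkylation followed by Pd-catalysed desulfonylation. This gives a ring-bearing geranyl sulfone and an (E,E)-8-bromogeranyl silyl ether, which comes from geraniol by SeO2 allylic oxidation.
- The ring-bearing geranyl sulfone comes from an (E)-enoate made by HWE olefination of a methyl ketone. That ketone is the hydroxy-dihydroionone 4-(2-hydroxy-2,6,6-trimethylcyclohexyl)butan-2-one.
- The only ring, both ring stereocentres and the tertiary alcohol form in one step: a proposed enantioselective protonation-initiated monocyclization of geranylacetone, terminated by the ketone oxygen and then hydrolysed.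

**Assumptions**
- (E)-Geranylacetone is purchased, or purified from the commercial isomer mixture.
- The IDPi enantiomer that gives the (1S,2S) ring is chosen by screening.
- CIP analysis of the target SMILES gives ring C1 = S (CH bearing the chain) and ring C6 = S (C(OH)Me). The chain CH2 and the OH-bearing carbon keep these labels in every ring-containing intermediate.

---

**Step 1**
Reactants: 1, (E)-geranylacetone, (5E)-6,10-dimethylundeca-5,9-dien-2-one
Product: 2, 4-[(1S,2S)-2-hydroxy-2,6,6-trimethylcyclohexyl]butan-2-one
Conditions: chiral IDPi acid (5 mol %), pentane/CH2Cl2 4:1, –30 °C, 72 h; then 1 M HCl (aq)/THF, 0 °C → rt, 30 min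
Reagents that add atoms: water, O (from the aqueous quench)
Why: Proposed new method: a confined chiral imidodiphosphorimidate (IDPi) protonates the prenyl alkene, and the (E)-trisubstituted alkene attacks it through a chair transition state. This forms the C1–C2 bond, fixes the ring-carbon stereocentre under chiral-anion control and gives a tertiary cation. The tethered ketone oxygen then traps the cation through the six-membered ring that closes onto the equatorial side chain. Trapping on the face anti to the axial gem-dimethyl group gives a trans-fused oxocarbenium and hence the OH trans to the side chain. Aqueous acid hydrolyses the oxocarbenium or enol ether to the hydroxy ketone with the C–O bond retained. The closest known chemistry is IDPi-catalysed protonation-initiated polyene cyclization (homofarnesol → ambrox type) together with cation–olefin–carbonyl (Prins-type) termination. What is new is using a ketone as an internal water surrogate to stop at the monocycle as a tertiary alcohol.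

**Step 2**
Reactants: 2, hydroxy ketone
Product: 3, ethyl (2E)-5-[(1S,2S)-2-hydroxy-2,6,6-trimethylcyclohexyl]-3-methylpent-2-enoate
Conditions: (EtO)2P(O)CH2CO2Et, NaH (2.6 equiv), THF, 0 → 60 °C; separate the Z isomer by AgNO3–silica chromatography
Reagents that add atoms: triethyl phosphonoacetate, CCOC(=O)CP(=O)(OCC)OCC
Why: Horner–Wadsworth–Emmons olefination of the methyl ketone gives mainly the E-enoate (about 4:1) by thermodynamic anti-elimination. The ketone is more than three bonds from C1, so the ring stereocentres are untouched.

**Step 3**
Reactants: 3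
Product: 4, ethyl (2E)-3-methyl-5-[(1S,2S)-2,6,6-trimethyl-2-(triethylsilyloxy)cyclohexyl]pent-2-enoate
Conditions: TESOTf, 2,6-lutidine, CH2Cl2, 0 °C
Reagents that add atoms: TESOTf, CC[Si](CC)(CC)OS(=O)(=O)C(F)(F)F
Why: Silylation of the tertiary alcohol is done at the ester stage because TESOTf would enolize a ketone. The TES ether survives the later DIBAL, organolithium and hydride steps, yet comes off with fluoride at the end.

**Step 4**
Reactants: 4
Product: 5, (2E)-3-methyl-5-[(1S,2S)-2,6,6-trimethyl-2-(triethylsilyloxy)cyclohexyl]pent-2-en-1-ol
Conditions: DIBAL-H (2.5 equiv), CH2Cl2, –78 °C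
Reagents that add atoms: none
Why: Ester-to-allylic-alcohol reduction; the trisubstituted alkene and the TES ether are unaffected.

**Step 5**
Reactants: 5
Product: 6, (1S,2S)-1-[(3E)-5-bromo-3-methylpent-3-en-1-yl]-2,6,6-trimethyl-2-(triethylsilyloxy)cyclohexane (the allylic bromide, used crude)
Conditions: CBr4, PPh3, CH2Cl2, 0 °C
Reagents that add atoms: carbon tetrabromide, BrC(Br)(Br)Br
Why: Appel bromination under neutral conditions converts the primary allylic alcohol by SN2 with no alkene isomerization and leaves the tertiary TES ether intact.

**Step 6**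
Reactants: 6
Product: 7, (E)-allyl phenyl sulfone with 3-methyl-5-[(1S,2S)-2,6,6-trimethyl-2-(triethylsilyloxy)cyclohexyl]pent-2-en-1-yl
Conditions: PhSO2Na, DMF, rt
Reagents that add atoms: sodium benzenesulfinate, [Na+].[O-]S(=O)c1ccccc1
Why: SN2 displacement of the allylic bromide by sulfinate gives the geranyl-type sulfone needed for Biellmann alkylation.

**Step 7**
Reactants: 8, geraniol, (2E)-3,7-dimethylocta-2,6-dien-1-ol
Product: 9, geranyl TBS ether
Conditions: TBSCl, imidazole, DMF, rt
Reagents that add atoms: TBSCl, CC(C)(C)[Si](C)(C)Cl
Why: Standard protection of the primary alcohol. TBS survives the SeO2 step, the organolithium step and the hydride step.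

**Step 8**
Reactants: 9
Product: 10, (2E,6E)-8-[(tert-butyldimethylsilyl)oxy]-2,6-dimethylocta-2,6-dien-1-ol
Conditions: SeO2 (10 mol %), TBHP (5–6 M in decane), CH2Cl2, 0 °C → rt
Reagents that add atoms: tert-butyl hydroperoxide, CC(C)(C)OO
Why: Sharpless SeO2/TBHP allylic oxidation of geranyl derivatives hydroxylates the terminal (E)-methyl group selectively. The electron-poorer silyloxy-bearing alkene is untouched.

**Step 9**
Reactants: 10
Product: 11, tert-butyl{[(2E,6E)-8-bromo-3,7-dimethylocta-2,6-dien-1-yl]oxy}dimethylsilane
Conditions: CBr4, PPh3, CH2Cl2, 0 °C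
Reagents that add atoms: carbon tetrabromide, BrC(Br)(Br)Br
Why: Appel bromination of the primary allylic alcohol, with both alkene geometries retained.

**Step 10**
Reactants: 7 (sulfone) and 11 (bromide)
Product: 12, the alkylated allylic sulfone, obtained as a mixture of epimers at the sulfone carbon
Conditions: n-BuLi (1.05 equiv), THF, –78 °C; then HMPA (or DMPU) and 11, –78 → –20 °C
Reagents that add atoms: none
Why: Biellmann alkylation, in which the α-sulfonyl allyl carbanion attacks the primary allylic bromide by SN2. It joins the two fragments at C9–C8 and keeps both E alkenes.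

**Step 11**
Reactants: 12
Product: 13, the bis-silyl-protected target (C1–OTBS, ring C–OTES)
Conditions: Pd(dppp)Cl2 (10 mol %), LiBHEt3 (4 equiv), THF, 0 °C
Reagents that add atoms: none
Why: Pd-catalysed hydrogenolysis of the allylic sulfone goes through a π-allyl palladium. Hydride adds at the less hindered secondary terminus, so the trisubstituted E alkene is regenerated at C10=C11. This is the standard polyprenyl route.

**Step 12**
Reactants: 13
Product: 14, preluffariellolide A
Conditions: TBAF (4 equiv), THF, 0 → 40 °C
Reagents that add atoms: none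
Why: Fluoride removes the primary TBS and the tertiary TES ethers. No acid is used, so the tertiary alcohol and the polyene are not ionized.

---

**Compound list**

| No. | Name | SMILES | Role |
|---|---|---|---|
| 1 | (E)-geranylacetone | CC(=O)CC/C=C(\C)CCC=C(C)C | starting material |
| 2 | 4-[(1S,2S)-2-hydroxy-2,6,6-trimethylcyclohexyl]butan-2-one | CC(=O)CC[C@H]1C(C)(C)CCC[C@]1(C)O | intermediate |
| 3 | ethyl (2E)-5-[(1S,2S)-2-hydroxy-2,6,6-trimethylcyclohexyl]-3-methylpent-2-enoate | CCOC(=O)/C=C(\C)CC[C@H]1C(C)(C)CCC[C@]1(C)O | intermediate |
| 4 | TES ether of 3 | CCOC(=O)/C=C(\C)CC[C@H]1C(C)(C)CCC[C@]1(C)O[Si](CC)(CC)CC | intermediate |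
| 5 | (2E)-allylic alcohol | OC/C=C(\C)CC[C@H]1C(C)(C)CCC[C@]1(C)O[Si](CC)(CC)CC | intermediate |
| 6 | (2E)-allylic bromide | BrC/C=C(\C)CC[C@H]1C(C)(C)CCC[C@]1(C)O[Si](CC)(CC)CC | intermediate |
| 7 | (2E)-allyl phenyl sulfone | O=S(=O)(c1ccccc1)C/C=C(\C)CC[C@H]1C(C)(C)CCC[C@]1(C)O[Si](CC)(CC)CC | intermediate |
| 8 | geraniol | CC(C)=CCC/C(C)=C/CO | starting material |
| 9 | geranyl TBS ether | CC(C)(C)[Si](C)(C)OC/C=C(\C)CCC=C(C)C | intermediate |
| 10 | (2E,6E)-8-(TBSO)-2,6-dimethylocta-2,6-dien-1-ol (8-hydroxygeranyl TBS ether) | CC(C)(C)[Si](C)(C)OC/C=C(\C)CC/C=C(\C)CO | intermediate |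
| 11 | (2E,6E)-8-bromogeranyl TBS ether | CC(C)(C)[Si](C)(C)OC/C=C(\C)CC/C=C(\C)CBr | intermediate |
| 12 | alkylated allylic sulfone | CC(C)(C)[Si](C)(C)OC/C=C(\C)CC/C=C(\C)CC(S(=O)(=O)c1ccccc1)/C=C(\C)CC[C@H]1C(C)(C)CCC[C@]1(C)O[Si](CC)(CC)CC | intermediate |
| 13 | bis-silyl-protected target | CC(C)(C)[Si](C)(C)OC/C=C(\C)CC/C=C(\C)CC/C=C(\C)CC[C@H]1C(C)(C)CCC[C@]1(C)O[Si](CC)(CC)CC | intermediate |
| 14 | preluffariellolide A | C/C(=C\CO)CC/C=C(\C)CC/C=C(\C)CC[C@H]1C(C)(C)CCC[C@]1(C)O | target |

**Total steps:** 12
**Longest linear sequence:** 9 steps (1 → 2 → 3 → 4 → 5 → 6 → 7 → 12 → 13 → 14, i.e. steps 1–6 and 10–12)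

**Three steps most likely to fail**
1. **Step 1 (proposed new cyclization).** The ketone may sequester the acid, and elimination or cis-fused capture may compete, giving low ee or dr.
   - Fallback: use a racemic known route. Make dihydro-α-ionone from commercial α-ionone, then ketalize, epoxidize with mCPBA (anti to the side chain), open with LiAlH4 at the secondary carbon and deketalize to give racemic 2. Resolve it by preparative chiral-phase HPLC to get the (1S,2S) enantiomer.
2. **Step 8 (SeO2 oxidation).** It gives only moderate yield and some over-oxidation.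
   - Fallback: avoid allylic oxidation. Use commercial ethyl (E)-4-bromo-3-methylbut-2-enoate as the electrophile in Step 10. After desulfonylation, extend with DIBAL reduction, Appel bromination, acetoacetate alkylation and decarboxylation, then HWE and DIBAL reduction to install C1–C4.
3. **Step 11 (Pd/LiBHEt3 desulfonylation).** Regiochemical leakage could move the alkene or give Z isomers.
   - Fallback: drop the sulfone coupling. Iterate Carroll-type acetoacetate alkylation and decarboxylation, HWE and DIBAL reduction from allylic bromide 6, then remove the silyl groups.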